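**Assumptions:** Compounds 1, 3, 7, 11 and 13 are catalogue chemicals. Diastereomer mixtures from Steps 6 and 8 are separated on silica. The desired C2/C3 trans ring fusion is the major outcome of Step 12.

## Retrosynthetic overview
1. Global desilylation of the tetra-silylated skeleton 17 gives the target 18.
2. The dihydrobenzofuran C3–C3a bond (and the trans-C3 stereocentre) comes from a photochemical Ni/NHC deoxygenative ring closure of an aryl iodide that carries a secondary C3 alcohol (16).
3. The C2–O1 ether comes from Mitsunobu inversion of a benzylic carbinol (12) with 5-iodovanillin. The carbinol is the Felkin adduct of a syringyl-lithium and (S)-glyceraldehyde acetonide.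
4. The β-O-4 unit is built first. Mitsunobu inversion of a chiral glycerol derivative with bromosyringol gives the Cβ ether. A Felkin-anti addition of a guaiacyl Grignard to the resulting α-aryloxy aldehyde sets Cα (erythro).
5. Ring order: the syringyl ether (β-O-4) is made first, then the C2–O1 bond, then the C3–C3a bond.

## Route

**Step 1**
Reactants: 1 (S)-3-(TBSO)propane-1,2-diol
Product: 2 (2R)-1-OTBDPS-3-OTBS-propan-2-ol
Conditions: TBDPSCl, imidazole, DMF, 0 °C → rt
Reagents that add atoms: TBDPSCl, `CC(C)(C)[Si](Cl)(c1ccccc1)c1ccccc1`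
Why: Silylation occurs selectively at the primary OH, leaving the secondary carbinol, the future Cβ, free with its pool configuration intact.

**Step 2**
Reactants: 2; 3 4-bromo-2,6-dimethoxyphenol
Product: 4 (2S)-2-(4-bromo-2,6-dimethoxyphenoxy)-1-OTBDPS-3-OTBS-propane
Conditions: PPh3, DIAD, THF, 0 °C → rt (ADDP/PBu3, 50 °C if sluggish)
Reagents that add atoms: none
Why: Mitsunobu etherification goes by SN2 with inversion, converting the pool stereocentre into the required Cβ configuration, which is R in the target.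

**Step 3**
Reactants: 4
Product: 5 (2S)-2-(4-bromo-2,6-dimethoxyphenoxy)-3-OTBDPS-propan-1-ol
Conditions: CSA (0.1 equiv), MeOH/CH2Cl2 1:1, 0 °C
Reagents that add atoms: none
Why: Acid-catalysed methanolysis cleaves the primary TBS ether selectively and leaves the TBDPS ether.

**Step 4**
Reactants: 5
Product: 6 (2R)-2-(4-bromo-2,6-dimethoxyphenoxy)-3-OTBDPS-propanal
Conditions: Dess–Martin periodinane, NaHCO3, CH2Cl2, 0 °C; use crude at once
Reagents that add atoms: none
Why: Mild buffered oxidation avoids epimerising the α-aryloxy stereocentre.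

**Step 5**
Reactants: 7 4-bromo-2-methoxyphenol
Product: 8 (4-bromo-2-methoxyphenoxy)TBS
Conditions: TBSCl, imidazole, CH2Cl2, rt
Reagents that add atoms: TBSCl, `CC(C)(C)[Si](C)(C)Cl`
Why: This masks the guaiacyl phenol so that its Grignard reagent can be formed.

**Step 6**
Reactants: 8 (as ArMgBr; Mg, THF, reflux) and 6
Product: 9 (1S,2R)-1-[4-(TBSO)-3-methoxyphenyl]-2-(4-bromo-2,6-dimethoxyphenoxy)-3-OTBDPS-propan-1-ol
Conditions: 8 + Mg turnings, I2 (cat.), THF, reflux; then 6, THF, –78 → 0 °C; separate diastereomers by chromatography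
Reagents that add atoms: none
Why: Polar Felkin–Anh addition of the Grignard anti to the perpendicular aryloxy group (non-chelating, silyl-protected γ-OH) gives the anti, i.e. erythro, 1,2-aryloxy alcohol (Cα S from Cβ R).

**Step 7**
Reactants: 9
Product: 10 Cα-O-TBS ether of 9
Conditions: TBSOTf, 2,6-lutidine, CH2Cl2, –78 → 0 °C
Reagents that add atoms: TBSOTf, `CC(C)(C)[Si](C)(C)OS(=O)(=O)C(F)(F)F`
Why: Protecting Cα-OH is needed for the lithiation (Step 8) and the Mitsunobu (Step 9) that follow.

**Step 8**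
Reactants: 10; 11 (S)-2,3-O-isopropylideneglyceraldehyde
Product: 12, the aryl (S)-acetonide carbinol, benzylic carbon R (erythro)
Conditions: t-BuLi (2.1 equiv), THF, –78 °C; then 11; separate diastereomers
Reagents that add atoms: none
Why: Br/Li exchange gives the syringyl-lithium, which adds to the aldehyde by Felkin–Anh control. The anti adduct (2R,3S) is the major diastereomer and fixes the future C2 centre; the glyceraldehyde carbon is later used as the C3 handle.

**Step 9**
Reactants: 12; 13 5-iodovanillin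
Product: 14 aryl ether with inverted benzylic centre (S, CIP)
Conditions: PPh3, DIAD (or ADDP/PBu3), THF, 0 °C → rt
Reagents that add atoms: none
Why: Mitsunobu inversion with the acidic phenol forms the C2–O1 bond and gives the geometry needed at C2 (R in the target).

**Step 10**
Reactants: 14
Product: 15 diol
Conditions: Zn(NO3)2·6H2O, MeCN, 50 °C
Reagents that add atoms: water, `O`
Why: Lewis-acid hydrolysis of the terminal acetonide is chemoselective and leaves the silyl ethers.

**Step 11**
Reactants: 15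
Product: 16 C9-OTBDPS, secondary C3-OH
Conditions: TBDPSCl (1.05 equiv), imidazole, DMF, 0 °C
Reagents that add atoms: TBDPSCl, `CC(C)(C)[Si](Cl)(c1ccccc1)c1ccccc1`
Why: Only the primary OH is silylated; the hindered secondary C3-OH stays free as the radical precursor.

**Step 12**
Reactants: 16
Product: 17 silylated 2,3-trans-dihydrobenzofuran
Conditions: benzoxazolium NHC salt, pyridine or DBU, then NiBr2·glyme/dtbbpy, [Ir{dF(CF3)ppy}2(dtbbpy)]PF6, blue LEDs, DMA, rt (redox-neutral)
Reagents that add atoms: none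
Why: Proposed new method: intramolecular deoxygenative Csp3–Csp2 coupling of an unactivated secondary alcohol with a tethered aryl iodide. The alcohol is activated as its NHC adduct, and Ir* oxidation fragments this adduct to a C3 radical plus benzoxazolone. Ni(0) inserts into the tethered Ar–I, the radical is captured intramolecularly, and Ni(III) reductive elimination closes the five-membered ring. The closest known reactions are the intermolecular NHC-alcohol/Ni/photoredox arylation and intramolecular Ni aryl–alkyl reductive couplings. The original C3 carbinol centre is erased, and the new C3 centre is set by the adjacent C2 aryl group, which places CH2OTBDPS trans to it (3S).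

**Step 13**
Reactants: 17
Product: 18 target
Conditions: TBAF/AcOH (1:1, 6 equiv each), THF, 0 °C → rt
Reagents that add atoms: none
Why: Fluoride removes all four silyl groups (aryl-OTBS, Cα-OTBS, two TBDPS ethers); no stereocentre is acidic or affected, and the aldehyde survives the buffered conditions.

## Compound list
1 | (2S)-3-(TBSO)propane-1,2-diol | `CC(C)(C)[Si](C)(C)OC[C@@H](O)CO` | starting material
2 | (2R)-1-OTBDPS-3-OTBS-propan-2-ol | `CC(C)(C)[Si](C)(C)OC[C@@H](O)CO[Si](c1ccccc1)(c1ccccc1)C(C)(C)C` | intermediate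
3 | 4-bromo-2,6-dimethoxyphenol | `COc1cc(Br)cc(OC)c1O` | starting material
4 | (2S)-aryl ether, OTBS/OTBDPS | `CC(C)(C)[Si](C)(C)OC[C@H](Oc1c(OC)cc(Br)cc1OC)CO[Si](c1ccccc1)(c1ccccc1)C(C)(C)C` | intermediate
5 | (2S)-2-(bromosyringyloxy)-3-OTBDPS-propan-1-ol | `OC[C@H](Oc1c(OC)cc(Br)cc1OC)CO[Si](c1ccccc1)(c1ccccc1)C(C)(C)C` | intermediate
6 | (2R)-2-(bromosyringyloxy)-3-OTBDPS-propanal | `O=C[C@H](Oc1c(OC)cc(Br)cc1OC)CO[Si](c1ccccc1)(c1ccccc1)C(C)(C)C` | intermediate
7 | 4-bromo-2-methoxyphenol | `COc1cc(Br)ccc1O` | starting material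
8 | (4-bromo-2-methoxyphenoxy)TBS | `COc1cc(Br)ccc1O[Si](C)(C)C(C)(C)C` | intermediate
9 | (1S,2R) erythro Cα-alcohol | `COc1cc([C@H](O)[C@@H](CO[Si](c2ccccc2)(c2ccccc2)C(C)(C)C)Oc2c(OC)cc(Br)cc2OC)ccc1O[Si](C)(C)C(C)(C)C` | intermediate
10 | Cα-OTBS derivative of 9 | `COc1cc([C@H](O[Si](C)(C)C(C)(C)C)[C@@H](CO[Si](c2ccccc2)(c2ccccc2)C(C)(C)C)Oc2c(OC)cc(Br)cc2OC)ccc1O[Si](C)(C)C(C)(C)C` | intermediate
11 | (S)-2,3-O-isopropylideneglyceraldehyde | `O=C[C@@H]1COC(C)(C)O1` | starting material
12 | syringyl (R)-carbinol / (S)-acetonide | `COc1cc([C@H](O[Si](C)(C)C(C)(C)C)[C@@H](CO[Si](c2ccccc2)(c2ccccc2)C(C)(C)C)Oc2c(OC)cc([C@@H](O)[C@@H]3COC(C)(C)O3)cc2OC)ccc1O[Si](C)(C)C(C)(C)C` | intermediate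
13 | 5-iodovanillin | `COc1cc(C=O)cc(I)c1O` | starting material
14 | Mitsunobu ether (C2 inverted) | `COc1cc([C@H](O[Si](C)(C)C(C)(C)C)[C@@H](CO[Si](c2ccccc2)(c2ccccc2)C(C)(C)C)Oc2c(OC)cc([C@H](Oc3c(OC)cc(C=O)cc3I)[C@@H]3COC(C)(C)O3)cc2OC)ccc1O[Si](C)(C)C(C)(C)C` | intermediate
15 | diol | `COc1cc([C@H](O[Si](C)(C)C(C)(C)C)[C@@H](CO[Si](c2ccccc2)(c2ccccc2)C(C)(C)C)Oc2c(OC)cc([C@H](Oc3c(OC)cc(C=O)cc3I)[C@@H](O)CO)cc2OC)ccc1O[Si](C)(C)C(C)(C)C` | intermediate
16 | C9-OTBDPS, C3-OH aryl iodide | `COc1cc([C@H](O[Si](C)(C)C(C)(C)C)[C@@H](CO[Si](c2ccccc2)(c2ccccc2)C(C)(C)C)Oc2c(OC)cc([C@H](Oc3c(OC)cc(C=O)cc3I)[C@@H](O)CO[Si](c3ccccc3)(c3ccccc3)C(C)(C)C)cc2OC)ccc1O[Si](C)(C)C(C)(C)C` | intermediate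
17 | silylated dihydrobenzofuran | `COc1cc([C@H](O[Si](C)(C)C(C)(C)C)[C@@H](CO[Si](c2ccccc2)(c2ccccc2)C(C)(C)C)Oc2c(OC)cc([C@@H]3Oc4c(OC)cc(C=O)cc4[C@H]3CO[Si](c3ccccc3)(c3ccccc3)C(C)(C)C)cc2OC)ccc1O[Si](C)(C)C(C)(C)C` | intermediate
18 | target | `COc1cc([C@H](O)[C@@H](CO)Oc2c(OC)cc([C@@H]3Oc4c(OC)cc(C=O)cc4[C@H]3CO)cc2OC)ccc1O` | target

## Totals
Total steps: 13. Longest linear sequence: 12 (Steps 1, 2, 3, 4, 6, 7, 8, 9, 10, 11, 12, 13).

## Three steps most likely to fail
1. **Step 12 (proposed new ring closure).** Risks are β-aryloxy radical fragmentation, Ar–I hydrodehalogenation, and aldehyde interference with the NHC. Fallback (known chemistry): convert diol 15 to the terminal alkene (I2, PPh3, imidazole), then run a photoredox 5-exo aryl-radical cyclisation with O2 or TEMPO trapping at C9 (Zn/AcOH N–O cleavage for the TEMPO adduct). The C3 stereocentre is again set by the C2 substituent.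
2. **Step 6 (Felkin selectivity on the α-aryloxy aldehyde).** Low dr would give the threo isomer. Fallback: oxidise 6 to the acid, make the Weinreb amide, add the guaiacyl Grignard to give the aryl ketone, remove the γ-silyl group, and reduce with Et2BOMe/NaBH4. The six-membered boron chelate with the Cβ-OAr equatorial delivers the erythro (αS,βR) diol.
3. **Step 9 (hindered Mitsunobu at an electron-rich benzylic carbinol).** Risks are SN1 racemisation and low conversion with the ortho-I/OMe phenol. Fallback: use (R)-glyceraldehyde acetonide in Step 8 to obtain the (2S)-carbinol, then form the aryl ether by SNAr of its alkoxide on 4-fluoro-3-iodo-5-methoxybenzaldehyde (retention at C2).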